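A small charge of Q, stirred with L in the cold, goes in large part to Z, and Z can stand partly as crystals D, which are counted in it. The steps considered also give X and, with L, E.

| flask | Q | L | temperature | remark | time |
|---|---|---|---|---|---|
| larch | 0.61 M | 0.41 M | −18 °C | run made earlier |  |
| alder | 0.61 M | 0.92 M | −1 °C | run made earlier |  |
| ash | 1.2 M | 0.61 M | −18 °C | run made earlier |  |
| theta | 0.61 M | 0.610 M | 5 °C |  | 80 min |
| delta | 0.61 M | 0.610 M | −10 °C |  | 80 min |
| beta | 0.61 M | 0.610 M | −25 °C |  | 80 min |

| run | time / min | Z / % |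
|---|---|---|
| larch | 10.0 | 28.8 |
| larch | 30.0 | 53.5 |
| larch | 50.0 | 61.1 |
| larch | 80.0 | 63.3 |
| larch | 120 | 62.3 |
| larch | 150 | 60.1 |
| alder | 3.00 | 58.6 |
| alder | 10.0 | 64.7 |
| alder | 15.0 | 60.4 |
| alder | 25.0 | 57.7 |
| alder | 40.0 | 49.7 |
| alder | 50.0 | 48.4 |
| ash | 12.0 | 35.0 |
| ash | 25.0 | 50.6 |
| ash | 50.0 | 61.9 |
| ash | 80.0 | 61.0 |
| ash | 150 | 61.5 |

(scatter of a reading: 1 percentage point)

- for Z the D are counted in
- as a solid, counted per litre of solution: D
- reactions considered so far: Q <-> J; Q -> Z; J -> X; Z <-> X; Q + L -> E; J <-> G; D <-> Z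
- in a conversion J counts as not yet reacted

* the best flask by amount of Z, in percent of the Q charged; "all alike" if 1.5 percentage points covers them all (theta / delta / beta / all alike)
* amount of Z at the end, in percent of the Q charged, theta
* amount of Z at the end, in percent of the Q charged, delta
* amount of Z at the end, in percent of the Q charged, beta

The readings hold a puzzle. Alder, at −1 °C, shows 58.6 % of Z after 3.00 min, while larch, at −18 °C, shows 53.5 % after 30.0 min. Yet at 50.0 min alder holds 48.4 % and larch 61.1 %, so the faster run has less Z. The tops clear this up. They read 64.7 % and 63.3 %, about equal, with a mean of 64.0 %. In alder and larch the readings of Z rise and then fall, like a kinetic product, and the two runs part in the fall.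

So each fall is replaced by its mean. From its top, alder loses a fraction 0.00408 min⁻¹ of the charge, larch 4.57 × 10⁻⁴ min⁻¹. Alder's straight line stands above its readings at 15.0 min and 40.0 min by 2.3 percentage points and 2.8 points, and the scatter is 1 point, so the mean carries an error of about that size. Alder and larch differ in L as well as in temperature. Counting the difference as temperature, the logarithm of the fall climbs 0.129 K⁻¹. Delta is then reckoned to fall by 0.00128 min⁻¹, and over 80 min that comes to 10.2 %. This is the hold loss, the mean fall times the time in the flask. Taken from the mean top, it leaves delta 53.8 % in this reckoning. Theta's hold loss is 70.6 %, more than the top, so its straight line fails before the end and the reckoning says merely that Z in theta ends far below the top. Beta's is 1.49 %, small beside the top, so for beta the question is how far the rise has come, which this number does not cover.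

The forecast gives theta 25 % (17 % to 38 %), delta 56 % (51 % to 60 %) and beta 52 % (45 % to 58 %), and its best flask is delta: “Delta is best, but its margin over beta is modest”. Its delta stands 2.2 points above the reckoning here.

The flasks give theta 29.8 %, delta 56.6 % and beta 49.2 %, so the best is delta.

    Q ⇌ J (K = 18.0, k = 0.00490 s⁻¹, Ea = 77.0 kJ mol⁻¹, ΔH = −59.0 kJ mol⁻¹)
    Q → Z (k = 0.0170 s⁻¹, Ea = 83.0 kJ mol⁻¹)
    J → X (k = 1.10 s⁻¹, Ea = 66.0 kJ mol⁻¹)
    Z ⇌ X (K = 2.70, k = 5.60 × 10⁻⁴ s⁻¹, Ea = 82.0 kJ mol⁻¹, ΔH = −82.0 kJ mol⁻¹)
    Q + L → E (k = 0.00210 L mol⁻¹ s⁻¹, Ea = 59.0 kJ mol⁻¹)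
    J ⇌ G (K = 1.30, k = 0.00500 s⁻¹, Ea = 68.0 kJ mol⁻¹, ΔH = −22.0 kJ mol⁻¹)
    D ⇌ Z, rate k7*(cs7 - [Z]) while solid is left; crystals form when [Z] > cs7 (solubility = 0.210 M, k = 0.0150 s⁻¹)
    (constants at 5 °C)

In delta, D stood at 28.2 % after 40.0 min and 22.4 % after 80.0 min, while Z → X ran and Z fell by 0.00145 min⁻¹, against the reckoned 0.00128 min⁻¹; delta's Z ended 7.4 points under the mean top read in alder and larch, against a hold loss of 10.2 %. In theta, D went from 11.4 % after 40.0 min to 0 % after 80.0 min, while Z passed to X. Theta read at 2.5 h has a hold loss of 132 %, again above the top, so the line is past its use. The computed Z is 25.7 %, beside 68.9 % of X.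

The earlier runs and the new flask were generated by integration with made-up constants, noise included.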